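**Retrosynthetic overview**
1. Target 14 ⇐ global O-debenzylation of 13 ⇐ dehydrogenation of the lower heterocycle of a (4β→5)-linked homodimer of one 2,3-cis-flavan-3,4-diol. A flavonol A-ring is too electron-poor to capture a C4 cation; its diol form is not.
2. Homodimer 10 ⇐ acid-mediated self-condensation of monomer 8: C4 cation plus C5 of a second molecule (para to its only free phenol); this sets C4.
3. Monomer 8 ⇐ enantioselective all-cis hydrogenation of flavonol 5; this sets C2 and C3.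
4. Flavonol 5 ⇐ chalcone 4 by Algar–Flynn–Oyamada oxidative cyclisation (the only ring-forming step; it supplies both heterocycles) ⇐ Claisen–Schmidt condensation of 2 and 3.
5. Ring order: the pyranone ring of 5 is made first, reduced to the pyran ring of both halves, and the lower one is returned to the flavonol level last.

Assumption: the biosynthesis is taken as chalcone → oxidative cyclisation → flavonol / 2,3-cis-flavan-3,4-diol (melanoxetin / melacacidin), capture of the diol's C4 cation by C5 of a second unit, and dehydrogenation of that unit to the flavonol; the ligand antipode in step 3 is the one that gives (2R,3R), fixed by a first run.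

**Step 1**
Reactants: 1 gallacetophenone [1-(2,3,4-trihydroxyphenyl)ethanone]
Product: 2 1-[4-(benzyloxy)-2,3-dihydroxyphenyl]ethanone
Conditions: BnBr (1.05 equiv), NaHCO3 (1.3 equiv), NaI (cat.), MeCN, 60 °C
Reagents that add atoms: benzyl bromide, BrCc1ccccc1
Why: Williamson etherification under weak base alkylates only the most acidic 4-OH (para to the acetyl; 2-OH is hydrogen-bonded to C=O), which leaves the future 8-OH free as the para-directing group for step 4.

**Step 2**
Reactants: 2 1-[4-(benzyloxy)-2,3-dihydroxyphenyl]ethanone; 3 3,4-bis(benzyloxy)benzaldehyde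
Product: 5 7-(benzyloxy)-2-[3,4-bis(benzyloxy)phenyl]-3,8-dihydroxy-4H-chromen-4-one (7,3',4'-tri-O-benzylmelanoxetin), via 2',3'-dihydroxychalcone 4 (not isolated)
Conditions: KOH (50% aq), EtOH, rt, 48 h, Ar; then 30% H2O2, 0 °C → rt; HCl work-up
Reagents that add atoms: hydrogen peroxide, OO
Why: Claisen–Schmidt condensation followed by Algar–Flynn–Oyamada oxidative cyclisation, in which the 2'-phenoxide closes the six-membered ring at the β-carbon and the dihydroflavonol is oxidised on to the flavonol (6'-H chalcones give flavonols, not aurones); no stereocentre is formed.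

**Step 3**
Reactants: 5 7,3',4'-tri-O-benzylmelanoxetin
Product: 8 (2R,3R,4R)-7-(benzyloxy)-2-[3,4-bis(benzyloxy)phenyl]chromane-3,4,8-triol (7,3',4'-tri-O-benzylmelacacidin), via 3,8-bis-O-trimethylsilyl flavonol 6 (not isolated), via 3,8-bis-O-trimethylsilyl all-cis diol 7 (not isolated)
Conditions: HMDS, cat. (NH4)2SO4, PhMe, 80 °C, evaporate; Ru(cod)(2-methylallyl)2 (5 mol %), (R,R)-SINpEt·HBF4 (10 mol %), KOt-Bu (10 mol %), H2 (120 bar), PhMe–hexane, 40 °C; then MeOH, cat. K2CO3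
Reagents that add atoms: none
Why: Proposed new method: the silylated flavonol is a flavone-type vinylogous ester with its chelating, acidic OH groups masked, so a chiral Ru(II)–bis-NHC hydride should add H2 syn to one enantioface of C2=C3 (setting C2 R and, by syn addition, the 2,3-cis C3 R) and then reduce C4=O from the same open face to the all-cis diol; the closest known reactions are the Ru–NHC asymmetric hydrogenation of flavones and chromones to cis-flavan-4-ols and the heterogeneous cis,cis-hydrogenation of 7,8,3',4'-tetra-O-alkylflavonols to racemic melacacidin ethers, and the C4 configuration is inconsequential because C4 is later ionised (upper unit) or oxidised (lower unit).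

**Step 4**
Reactants: 8 7,3',4'-tri-O-benzylmelacacidin (two molecules; one ionises, one is the nucleophile)
Product: 10 7,3',4'-tri-O-benzylepimesquitol-(4β→5)-7,3',4'-tri-O-benzylmelacacidin [upper unit 2R,3R,4S; lower unit 2R,3R,4R], via C4 benzylic cation 9 (not isolated)
Conditions: TsOH·H2O (10 mol %), HFIP–CH2Cl2 (1:4), 0.02 M, 0 °C; NaHCO3 quench at ~50% conversion, unreacted 8 recycled
Reagents that add atoms: none
Why: Dehydrative Friedel–Crafts self-condensation of the proanthocyanidin type, in which the 7-OBn-stabilised C4 cation is attacked by C5 of a second molecule (para to its only free phenol, both ortho positions blocked) from the β-face anti to the cis 2-aryl/3-OH pair, setting C4 as 4S (3,4-trans); any C4-epimerised lower diol converges in step 6.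

**Step 5**
Reactants: 10 hexa-O-benzyl dimer with two free 8-OH groups
Product: 11 7,8,3',4'-tetra-O-benzylepimesquitol-(4β→5)-7,8,3',4'-tetra-O-benzylmelacacidin
Conditions: BnBr (2.4 equiv), K2CO3 (3 equiv), DMF, rt
Reagents that add atoms: benzyl bromide, BrCc1ccccc1
Why: Williamson etherification in which only the two phenols ionise under carbonate, capping them so that DDQ cannot oxidise the p-hydroxybenzhydryl system to a quinone methide in step 6; the three aliphatic hydroxyls and all stereocentres are untouched.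

**Step 6**
Reactants: 11 octa-O-benzyl dimer with a lower cis-3,4-diol
Product: 13 7,8,3',4'-tetra-O-benzylepimesquitol-(4β→5)-7,8,3',4'-tetra-O-benzylmelanoxetin, via lower-unit 2,3-cis-dihydroflavonol 12 (not isolated)
Conditions: DDQ (1.3 equiv), CH2Cl2, 0 °C → rt; then MeOH, K2CO3 (3 equiv), O2 (1 atm), rt, same flask
Reagents that add atoms: none
Why: DDQ abstracts hydride only from the lower C4–H (a benzylic carbinol para to 7-OBn) to give the aryl ketone, and the α-ketol is then dehydrogenated through its enediolate by O2 (the closing stage of an Algar–Flynn–Oyamada sequence) to the flavonol, whereas the upper unit has no benzylic carbinol, its C4–H is quasi-equatorial and hindered, and its three stereocentres are not enolisable.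

**Step 7**
Reactants: 13 octa-O-benzyl target
Product: 14 epimesquitol-(4β→5)-melanoxetin (target)
Conditions: H2 (1 atm), Pd(OH)2/C, THF–MeOH, rt
Reagents that add atoms: none
Why: Hydrogenolysis of the eight aryl benzyl ethers; the flavonol C2=C3, the C2–O1 bond and the C4–aryl bond survive at 1 atm, so no stereocentre is touched.

**Compound list**
1 | gallacetophenone, 1-(2,3,4-trihydroxyphenyl)ethanone | CC(=O)c1ccc(O)c(O)c1O | starting material
2 | 1-[4-(benzyloxy)-2,3-dihydroxyphenyl]ethanone | CC(=O)c1ccc(OCc2ccccc2)c(O)c1O | intermediate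
3 | 3,4-bis(benzyloxy)benzaldehyde | O=Cc1ccc(OCc2ccccc2)c(OCc2ccccc2)c1 | starting material
4 | (E)-1-[4-(benzyloxy)-2,3-dihydroxyphenyl]-3-[3,4-bis(benzyloxy)phenyl]prop-2-en-1-one (chalcone) | O=C(/C=C/c1ccc(OCc2ccccc2)c(OCc2ccccc2)c1)c1ccc(OCc2ccccc2)c(O)c1O | intermediate
5 | 7-(benzyloxy)-2-[3,4-bis(benzyloxy)phenyl]-3,8-dihydroxy-4H-chromen-4-one | O=c1c(O)c(-c2ccc(OCc3ccccc3)c(OCc3ccccc3)c2)oc2c(O)c(OCc3ccccc3)ccc12 | intermediate
6 | 3,8-bis(trimethylsilyl) ether of 5 | O=c1c(O[Si](C)(C)C)c(-c2ccc(OCc3ccccc3)c(OCc3ccccc3)c2)oc2c(O[Si](C)(C)C)c(OCc3ccccc3)ccc12 | intermediate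
7 | (2R,3R,4R)-7-(benzyloxy)-2-[3,4-bis(benzyloxy)phenyl]-3,8-bis(trimethylsilyloxy)chroman-4-ol | O[C@@H]1c2ccc(OCc3ccccc3)c(O[Si](C)(C)C)c2O[C@H](c2ccc(OCc3ccccc3)c(OCc3ccccc3)c2)[C@@H]1O[Si](C)(C)C | intermediate
8 | (2R,3R,4R)-7-(benzyloxy)-2-[3,4-bis(benzyloxy)phenyl]chromane-3,4,8-triol (all-cis) | O[C@@H]1c2ccc(OCc3ccccc3)c(O)c2O[C@H](c2ccc(OCc3ccccc3)c(OCc3ccccc3)c2)[C@@H]1O | intermediate
9 | (2R,3R)-7-(benzyloxy)-2-[3,4-bis(benzyloxy)phenyl]-3,8-dihydroxychroman-4-ylium (C4 benzylic cation) | [CH+]1c2ccc(OCc3ccccc3)c(O)c2O[C@H](c2ccc(OCc3ccccc3)c(OCc3ccccc3)c2)[C@@H]1O | intermediate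
10 | (4β→5) dimer: upper (2R,3R,4S)-7,3',4'-tri-O-benzyl-flavan-3,8-diol-4-yl on C5 of lower (2R,3R,4R)-7,3',4'-tri-O-benzyl-flavan-3,4,8-triol | O[C@@H]1c2c([C@H]3c4ccc(OCc5ccccc5)c(O)c4O[C@H](c4ccc(OCc5ccccc5)c(OCc5ccccc5)c4)[C@@H]3O)cc(OCc3ccccc3)c(O)c2O[C@H](c2ccc(OCc3ccccc3)c(OCc3ccccc3)c2)[C@@H]1O | intermediate
11 | 8,8''-di-O-benzyl ether of 10 (octa-O-benzyl; lower cis-3,4-diol) | O[C@@H]1c2c([C@H]3c4ccc(OCc5ccccc5)c(OCc5ccccc5)c4O[C@H](c4ccc(OCc5ccccc5)c(OCc5ccccc5)c4)[C@@H]3O)cc(OCc3ccccc3)c(OCc3ccccc3)c2O[C@H](c2ccc(OCc3ccccc3)c(OCc3ccccc3)c2)[C@@H]1O | intermediate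
12 | octa-O-benzyl dimer with lower unit as (2R,3S)-3-hydroxyflavan-4-one (2,3-cis-dihydroflavonol) | O=C1c2c([C@H]3c4ccc(OCc5ccccc5)c(OCc5ccccc5)c4O[C@H](c4ccc(OCc5ccccc5)c(OCc5ccccc5)c4)[C@@H]3O)cc(OCc3ccccc3)c(OCc3ccccc3)c2O[C@H](c2ccc(OCc3ccccc3)c(OCc3ccccc3)c2)[C@@H]1O | intermediate
13 | octa-O-benzyl target: upper (2R,3R,4S)-7,8,3',4'-tetra-O-benzyl-flavan-3-ol-4-yl on C5 of 7,8,3',4'-tetra-O-benzyl-3-hydroxyflavone | O=c1c(O)c(-c2ccc(OCc3ccccc3)c(OCc3ccccc3)c2)oc2c(OCc3ccccc3)c(OCc3ccccc3)cc([C@H]3c4ccc(OCc5ccccc5)c(OCc5ccccc5)c4O[C@H](c4ccc(OCc5ccccc5)c(OCc5ccccc5)c4)[C@@H]3O)c12 | intermediate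
14 | epimesquitol-(4β→5)-melanoxetin: 5-[(2R,3R,4S)-2-(3,4-dihydroxyphenyl)-3,7,8-trihydroxychroman-4-yl]-2-(3,4-dihydroxyphenyl)-3,7,8-trihydroxy-4H-chromen-4-one | O=c1c(O)c(-c2ccc(O)c(O)c2)oc2c(O)c(O)cc([C@H]3c4ccc(O)c(O)c4O[C@H](c4ccc(O)c(O)c4)[C@@H]3O)c12 | target

**Totals**
Total steps: 7. Longest linear sequence: 7 (1 → 2 → 5 → 8 → 10 → 11 → 13 → 14; aldehyde 3 is purchased).

**Three steps most likely to fail, each with a fallback**

Step 3 (untested asymmetric hydrogenation of a tetrasubstituted 3-oxygenated flavone; conversion or ee may be poor). The fallback sets out from 5 and replaces catalytic asymmetric induction by racemic reduction plus resolution. Hydrogenation of 5 over Adams platinum in neutral EtOAc at 60 bar should leave the aryl benzyl ethers intact and gives the racemic all-cis triol F1. Acylation of its phenolic 8-OH with (1S)-camphanic chloride (Et3N, CH2Cl2, −30 °C) gives the 8-O-camphanate of the (2R,3R,4R) triol F2 and the 8-O-camphanate of the (2S,3S,4S) triol F3. These are separated by crystallisation or chromatography, and methanolysis of F2 (K2CO3, MeOH, 0 °C) returns to the route at 8.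

Step 4 (oligomerisation, O-alkylation or C6 attack in the Brønsted-acid self-condensation). The fallback sets out from 8 and separates electrophile from nucleophile. Part of 8 is converted with phenylmethanethiol and catalytic TsOH into the 4β-benzylsulfanyl flavan-3,8-diol F4 (2R,3S,4S; 3,4-trans). F4 is then activated with the thiophilic Lewis acid AgBF4 (THF, 0 °C) in the presence of 3–4 equiv of unactivated 8, which silver does not ionise, so the cation is generated slowly and only from F4. This comes back to the route at 10.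

Step 6 (DDQ may be slow if the lower C4–H is forced quasi-equatorial by the peri substituent, or may attack the upper unit). The fallback sets out from 11 and replaces benzylic selectivity by protecting-group differentiation of the cis-diol. 2,2-Dimethoxypropane with PPTS converts only the lower cis-3,4-diol into the 3,4-O-isopropylidene dimer F5. Acetylation (Ac2O, pyridine, DMAP) gives the upper 3-O-acetyl acetonide F6. Aqueous AcOH–THF removes the acetonide to give the upper 3-O-acetyl lower-diol dimer F7. Swern oxidation of both lower hydroxyls gives the 3,4-dione, which enolises to the upper 3-O-acetyl flavonol dimer F8. Methanolysis (K2CO3, MeOH) comes back to the route at 13.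

**Further compounds**
F1 | step 3 | racemic all-cis 7-(benzyloxy)-2-[3,4-bis(benzyloxy)phenyl]chromane-3,4,8-triol | O[C@@H]1c2ccc(OCc3ccccc3)c(O)c2O[C@H](c2ccc(OCc3ccccc3)c(OCc3ccccc3)c2)[C@@H]1O.O[C@H]1c2ccc(OCc3ccccc3)c(O)c2O[C@@H](c2ccc(OCc3ccccc3)c(OCc3ccccc3)c2)[C@H]1O
F2 | step 3 | 8-O-[(1S,4R)-camphanoyl] ester of the (2R,3R,4R) triol | O[C@@H]1c2ccc(OCc3ccccc3)c(OC(=O)[C@@]34CC[C@@](C)(C(=O)O3)C4(C)C)c2O[C@H](c2ccc(OCc3ccccc3)c(OCc3ccccc3)c2)[C@@H]1O
F3 | step 3 | 8-O-[(1S,4R)-camphanoyl] ester of the (2S,3S,4S) triol | O[C@H]1c2ccc(OCc3ccccc3)c(OC(=O)[C@@]34CC[C@@](C)(C(=O)O3)C4(C)C)c2O[C@@H](c2ccc(OCc3ccccc3)c(OCc3ccccc3)c2)[C@H]1O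
F4 | step 4 | (2R,3S,4S)-7-(benzyloxy)-4-(benzylsulfanyl)-2-[3,4-bis(benzyloxy)phenyl]chromane-3,8-diol | c1ccccc1CS[C@H]1c2ccc(OCc3ccccc3)c(O)c2O[C@H](c2ccc(OCc3ccccc3)c(OCc3ccccc3)c2)[C@@H]1O
F5 | step 6 | lower 3,4-O-isopropylidene derivative of 11 | CC1(C)O[C@@H]2c3c([C@H]4c5ccc(OCc6ccccc6)c(OCc6ccccc6)c5O[C@H](c5ccc(OCc6ccccc6)c(OCc6ccccc6)c5)[C@@H]4O)cc(OCc4ccccc4)c(OCc4ccccc4)c3O[C@H](c3ccc(OCc4ccccc4)c(OCc4ccccc4)c3)[C@@H]2O1
F6 | step 6 | upper 3-O-acetyl lower 3,4-O-isopropylidene derivative of 11 | CC1(C)O[C@@H]2c3c([C@H]4c5ccc(OCc6ccccc6)c(OCc6ccccc6)c5O[C@H](c5ccc(OCc6ccccc6)c(OCc6ccccc6)c5)[C@@H]4OC(C)=O)cc(OCc4ccccc4)c(OCc4ccccc4)c3O[C@H](c3ccc(OCc4ccccc4)c(OCc4ccccc4)c3)[C@@H]2O1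
F7 | step 6 | upper 3-O-acetyl derivative of 11 (lower cis-3,4-diol free) | O[C@@H]1c2c([C@H]3c4ccc(OCc5ccccc5)c(OCc5ccccc5)c4O[C@H](c4ccc(OCc5ccccc5)c(OCc5ccccc5)c4)[C@@H]3OC(C)=O)cc(OCc3ccccc3)c(OCc3ccccc3)c2O[C@H](c2ccc(OCc3ccccc3)c(OCc3ccccc3)c2)[C@@H]1O
F8 | step 6 | upper 3-O-acetyl derivative of 13 | O=c1c(O)c(-c2ccc(OCc3ccccc3)c(OCc3ccccc3)c2)oc2c(OCc3ccccc3)c(OCc3ccccc3)cc([C@H]3c4ccc(OCc5ccccc5)c(OCc5ccccc5)c4O[C@H](c4ccc(OCc5ccccc5)c(OCc5ccccc5)c4)[C@@H]3OC(C)=O)c12
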